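**Plan**

- Retrosynthesis (labdane numbering): the malonate C15–O ester bond, the C8=C17 methylene and the side-chain bonds C13=C14 and C11=C12 are cut first. This leaves an acyl carbon (C11) on C9 and an oxygen on C8.
- Ring A (C1–C5, C10) and ring B (C5–C10) are then opened together at C5–C10 and C8–C9. The resulting acyclic triene is cut at C6=C7 (cross-metathesis) and at C4–C5 (allylation of the tertiary cation of a geranate).
- Enabling feature: in ring B, C9 carries C11 next to the sp2 carbon C8 (a masked oxygen), and the quaternary C10 is shared with ring A. Ring B is therefore the Diels–Alder adduct of a C9=C10 enoyl dienophile and a C5=C6–C7=C8–O diene, joined through the C1–C4 chain of ring A.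
- Forward: the chain is joined linearly (geranate C10 unit, C5–C6 from allylsilane, C7–C8 from crotonaldehyde). Rings A and B then close in one cycloaddition, and C12–C16, C17 and the malonyl group follow.
- Stereochemistry: C5, C9 and C10 are set in the cycloaddition. The relative sense comes from the (E)-dienophile and the endo transition state with a chair tether; the absolute sense comes from the (S,S)-bis(oxazoline) ligand on divalent copper. C8 is transient, and 13E comes from an E-selective Horner–Wadsworth–Emmons reaction.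

Key step: step 7

**Remarks**

- Atom labels C1–C20 are the labdane positions of the target and are used for all intermediates. The target is (5R,9R,10R), the enantiomeric labdane series.
- Assumption: commercial methyl geranate is taken as the pure (2E) isomer.
- (S,S)-t-Bu-box = 2,2′-(propane-2,2-diyl)bis[(4S)-4-tert-butyl-4,5-dihydro-1,3-oxazole]. Its sense of induction is assigned by analogy with intermolecular reactions of the same catalyst.

**Route**

Step 1
Reactants: 1 methyl (2E)-3,7-dimethylocta-2,6-dienoate (methyl geranate)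
Product: 2 methyl (2E)-7-chloro-3,7-dimethyloct-2-enoate
Conditions: HCl (g), CH2Cl2, −30 °C → 0 °C
Reagents that add atoms: hydrogen chloride, Cl
Why: Markovnikov hydrochlorination protonates only the electron-rich trisubstituted alkene to the tertiary cation, which chloride captures, while the ester-conjugated alkene is too electron-poor to react and keeps its E geometry.

Step 2
Reactants: 2 methyl (2E)-7-chloro-3,7-dimethyloct-2-enoate; 3 allyltrimethylsilane
Product: 4 methyl (2E)-3,7,7-trimethyldeca-2,9-dienoate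
Conditions: TiCl4 (2.2 equiv), 3 (3 equiv), CH2Cl2, −78 °C
Reagents that add atoms: allyltrimethylsilane (3), C=CC[Si](C)(C)C
Why: Lewis acid-promoted tert-alkylation of an allylsilane (SE2′ allylation of a tertiary carbocation, a Hosomi–Sakurai-type process) should build the quaternary carbon (later C4), because TiCl4 ionises the C–Cl bond while the TiCl4-bound enoate is too deactivated to cyclise onto the cation.

Step 3
Reactants: 4 methyl (2E)-3,7,7-trimethyldeca-2,9-dienoate
Product: 5 (2E)-3,7,7-trimethyldeca-2,9-dienoic acid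
Conditions: LiOH, THF/MeOH/H2O, 50 °C; then 1 M HCl
Reagents that add atoms: lithium hydroxide, [Li+].[OH-]
Why: Saponification by acyl–oxygen cleavage is routine for 3-methyl-2-enoates and touches neither alkene.

Step 4
Reactants: 5 (2E)-3,7,7-trimethyldeca-2,9-dienoic acid; 6 1,3-oxazolidin-2-one
Product: 8 3-[(2E)-3,7,7-trimethyldeca-2,9-dienoyl]-1,3-oxazolidin-2-one, via mixed pivalic anhydride 7 (not isolated)
Conditions: PivCl, Et3N, THF, −20 °C; then 6, LiCl, rt
Reagents that add atoms: 1,3-oxazolidin-2-one (6), O=C1NCCO1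
Why: N-acylation of the oxazolidinone through the mixed pivalic anhydride with LiCl/Et3N is mild enough to avoid deconjugation of the β,β-disubstituted enoyl unit.

Step 5
Reactants: 8 3-[(2E)-3,7,7-trimethyldeca-2,9-dienoyl]-1,3-oxazolidin-2-one; 9 (E)-but-2-enal (crotonaldehyde)
Product: 10 3-[(2E,9E)-3,7,7-trimethyl-11-oxoundeca-2,9-dienoyl]-1,3-oxazolidin-2-one
Conditions: 9 (5 equiv), second-generation Hoveyda–Grubbs catalyst RuCl2(H2IMes)(=CH–C6H4-2-OiPr) (5 mol %), CH2Cl2, 40 °C
Reagents that add atoms: (E)-but-2-enal (9), C/C=C/C=O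
Why: Olefin cross-metathesis of the terminal alkene with crotonaldehyde should give the (E)-enal with loss of propene, the trisubstituted conjugated alkene of the imide being inert to the ruthenium carbene.

Step 6
Reactants: 10 3-[(2E,9E)-3,7,7-trimethyl-11-oxoundeca-2,9-dienoyl]-1,3-oxazolidin-2-one
Product: 11 3-[(2E,8E,10E)-11-{[tert-butyl(dimethyl)silyl]oxy}-3,7,7-trimethylundeca-2,8,10-trienoyl]-1,3-oxazolidin-2-one
Conditions: TBSOTf (1.2 equiv), Et3N, CH2Cl2, −78 °C → 0 °C
Reagents that add atoms: tert-butyldimethylsilyl trifluoromethanesulfonate, CC(C)(C)[Si](C)(C)OS(=O)(=O)C(F)(F)F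
Why: Soft enolisation (O-silylation of the aldehyde, then γ-deprotonation by Et3N) is the standard route from an enal to a 1-silyloxydiene; the aldehyde is far more Lewis basic than the imide, the tertiary alkyl group forces the new C5=C6 bond to be E, and the s-trans enal leads to the E enol ether.

Step 7
Reactants: 11 3-[(2E,8E,10E)-11-{[tert-butyl(dimethyl)silyl]oxy}-3,7,7-trimethylundeca-2,8,10-trienoyl]-1,3-oxazolidin-2-one
Product: 12 3-{[(1S,2R,4aR,8aR)-2-{[tert-butyl(dimethyl)silyl]oxy}-5,5,8a-trimethyl-1,2,4a,5,6,7,8,8a-octahydronaphthalen-1-yl]carbonyl}-1,3-oxazolidin-2-one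
Conditions: [Cu((S,S)-t-Bu-box)](SbF6)2 (10 mol %, made from CuCl2, AgSbF6 and the ligand), CH2Cl2, −20 °C → rt
Reagents that add atoms: none
Why: This is a Lewis acid-catalysed type 1 intramolecular Diels–Alder reaction of a 2,7,9-decatrienoyl imide, the closest known reaction being the enantioselective cycloaddition of N-enoyl oxazolidinones bound through both carbonyl groups to a chiral divalent copper bis(oxazoline) complex. Chelation lowers the LUMO of the s-cis C9=C10 dienophile, and the C8 silyloxy group raises the diene HOMO and makes C5 its nucleophilic end, so the hindered C5–C10 bond should form ahead of C8–C9 in a concerted, asynchronous [4+2] event (a stepwise Mukaiyama–Michael/aldol course would end at the same adduct). Ring B closes as the six-membered ring of the [4+2] itself, both new bonds lying in it, and ring A closes through the C5–C10 bond alone, fused to ring B, with the C1–C4 tether folded as a chair that the gem-dimethyl group on C4 favours. The endo transition state (imide carbonyl under the diene, tether anti) sets the trans fusion at C5/C10, the E geometry of the dienophile places C11 cis to the C10 methyl and so sets C9, the E enol ether places the C8 silyloxy group cis to C11 (a centre erased later), and the tert-butyl groups of the (S,S) ligand cover the Si face of C9 so that the diene adds to the Re face and fixes the absolute configuration. The step needs endo over exo selectivity, Re over Si selectivity and cycloaddition faster than loss of the silyl group; the first two rest on the rigid square-planar chelate and the all-E triene, the last on the non-nucleophilic SbF6 counter-ion, and the β,β-disubstituted dienophile is the demanding element that the electron-rich diene and the cationic catalyst are meant to offset.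

Step 8
Reactants: 12 3-{[(1S,2R,4aR,8aR)-2-{[tert-butyl(dimethyl)silyl]oxy}-5,5,8a-trimethyl-1,2,4a,5,6,7,8,8a-octahydronaphthalen-1-yl]carbonyl}-1,3-oxazolidin-2-one
Product: 13 [(1R,2R,4aR,8aR)-2-{[tert-butyl(dimethyl)silyl]oxy}-5,5,8a-trimethyl-1,2,4a,5,6,7,8,8a-octahydronaphthalen-1-yl]methanol
Conditions: LiBH4, H2O (1 equiv), Et2O, 0 °C
Reagents that add atoms: none
Why: Reductive cleavage of an N-acyl oxazolidinone with LiBH4 delivers the primary alcohol (C11) and frees the oxazolidinone without touching the silyl ether, the alkene or any stereocentre (the descriptor at C9 changes only through priorities).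

Step 9
Reactants: 13 [(1R,2R,4aR,8aR)-2-{[tert-butyl(dimethyl)silyl]oxy}-5,5,8a-trimethyl-1,2,4a,5,6,7,8,8a-octahydronaphthalen-1-yl]methanol
Product: 14 (1S,2R,4aR,8aR)-2-{[tert-butyl(dimethyl)silyl]oxy}-5,5,8a-trimethyl-1,2,4a,5,6,7,8,8a-octahydronaphthalene-1-carbaldehyde
Conditions: Dess–Martin periodinane, pyridine, CH2Cl2, 0 °C → rt
Reagents that add atoms: none
Why: Dess–Martin oxidation under buffered, non-basic conditions should give the aldehyde without epimerising C9 or eliminating the β-silyloxy group.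

Step 10
Reactants: 14 (1S,2R,4aR,8aR)-2-{[tert-butyl(dimethyl)silyl]oxy}-5,5,8a-trimethyl-1,2,4a,5,6,7,8,8a-octahydronaphthalene-1-carbaldehyde; 15 1-(triphenyl-λ5-phosphanylidene)propan-2-one
Product: 16 (3E)-4-[(1S,2R,4aR,8aR)-2-{[tert-butyl(dimethyl)silyl]oxy}-5,5,8a-trimethyl-1,2,4a,5,6,7,8,8a-octahydronaphthalen-1-yl]but-3-en-2-one
Conditions: 15 (2 equiv), toluene, 90 °C
Reagents that add atoms: 1-(triphenyl-λ5-phosphanylidene)propan-2-one (15), CC(=O)C=P(c1ccccc1)(c1ccccc1)c1ccccc1
Why: Wittig olefination with the stabilised, nearly neutral acetonyl ylide adds C12, C13 and C16 to the hindered aldehyde without enolising it, and the geometry of the new alkene is irrelevant because it is hydrogenated next.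

Step 11
Reactants: 16 (3E)-4-[(1S,2R,4aR,8aR)-2-{[tert-butyl(dimethyl)silyl]oxy}-5,5,8a-trimethyl-1,2,4a,5,6,7,8,8a-octahydronaphthalen-1-yl]but-3-en-2-one
Product: 17 4-[(1S,2R,4aR,8aR)-2-{[tert-butyl(dimethyl)silyl]oxy}-5,5,8a-trimethyldecahydronaphthalen-1-yl]butan-2-one
Conditions: H2 (1 atm), Pd/C, EtOAc, rt
Reagents that add atoms: none
Why: Heterogeneous catalytic hydrogenation saturates both the enone alkene and the ring C6=C7 alkene in one operation, creates no stereocentre and leaves the ketone and silyl ether intact in a non-protic solvent.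

Step 12
Reactants: 17 4-[(1S,2R,4aR,8aR)-2-{[tert-butyl(dimethyl)silyl]oxy}-5,5,8a-trimethyldecahydronaphthalen-1-yl]butan-2-one; 18 triethyl phosphonoacetate
Product: 19 ethyl (2E)-5-[(1S,2R,4aR,8aR)-2-{[tert-butyl(dimethyl)silyl]oxy}-5,5,8a-trimethyldecahydronaphthalen-1-yl]-3-methylpent-2-enoate
Conditions: 18, NaH, THF, 0 °C → 60 °C
Reagents that add atoms: triethyl phosphonoacetate (18), CCOC(=O)CP(=O)(OCC)OCC
Why: The Horner–Wadsworth–Emmons reaction of a methyl ketone adds C14 and C15 and favours the E trisubstituted enoate under equilibrating conditions, the minor Z isomer being removable by chromatography.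

Step 13
Reactants: 19 ethyl (2E)-5-[(1S,2R,4aR,8aR)-2-{[tert-butyl(dimethyl)silyl]oxy}-5,5,8a-trimethyldecahydronaphthalen-1-yl]-3-methylpent-2-enoate
Product: 20 ethyl (2E)-5-[(1S,2R,4aR,8aR)-2-hydroxy-5,5,8a-trimethyldecahydronaphthalen-1-yl]-3-methylpent-2-enoate
Conditions: HF·pyridine, THF/pyridine, 0 °C → rt
Reagents that add atoms: none
Why: Fluoride-mediated desilylation, driven by the strong Si–F bond, frees the C8 hydroxyl under buffered conditions that leave the enoate untouched.

Step 14
Reactants: 20 ethyl (2E)-5-[(1S,2R,4aR,8aR)-2-hydroxy-5,5,8a-trimethyldecahydronaphthalen-1-yl]-3-methylpent-2-enoate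
Product: 21 ethyl (2E)-3-methyl-5-[(1S,4aR,8aR)-5,5,8a-trimethyl-2-oxodecahydronaphthalen-1-yl]pent-2-enoate
Conditions: Dess–Martin periodinane, pyridine, CH2Cl2, rt
Reagents that add atoms: none
Why: Dess–Martin oxidation gives the C8 ketone; C9 becomes enolisable, but its side chain is already equatorial and cis to the C10 methyl, the thermodynamically preferred arrangement, so any equilibration should return the same configuration.

Step 15
Reactants: 21 ethyl (2E)-3-methyl-5-[(1S,4aR,8aR)-5,5,8a-trimethyl-2-oxodecahydronaphthalen-1-yl]pent-2-enoate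
Product: 22 ethyl (2E)-3-methyl-5-[(1R,4aR,8aR)-5,5,8a-trimethyl-2-methylidenedecahydronaphthalen-1-yl]pent-2-enoate
Conditions: Ph3PCH3Br, KOtBu, toluene, rt → 60 °C
Reagents that add atoms: methyltriphenylphosphonium bromide, C[P+](c1ccccc1)(c1ccccc1)c1ccccc1.[Br-]
Why: Wittig methylenation with the non-stabilised ylide converts the ketone into the C8=C17 methylene selectively over the β,β-disubstituted conjugated ester, which is a poor electrophile for the ylide.

Step 16
Reactants: 22 ethyl (2E)-3-methyl-5-[(1R,4aR,8aR)-5,5,8a-trimethyl-2-methylidenedecahydronaphthalen-1-yl]pent-2-enoate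
Product: 23 (2E)-3-methyl-5-[(1R,4aR,8aR)-5,5,8a-trimethyl-2-methylidenedecahydronaphthalen-1-yl]pent-2-en-1-ol
Conditions: iBu2AlH (2.5 equiv), CH2Cl2, −78 °C; aq. potassium sodium tartrate
Reagents that add atoms: none
Why: 1,2-Reduction of the enoate with iBu2AlH gives the (E)-allylic alcohol without touching either alkene.

Step 17
Reactants: 23 (2E)-3-methyl-5-[(1R,4aR,8aR)-5,5,8a-trimethyl-2-methylidenedecahydronaphthalen-1-yl]pent-2-en-1-ol; 24 2,2-dimethyl-1,3-dioxane-4,6-dione (Meldrum's acid)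
Product: 25 3-{[(2E)-3-methyl-5-[(1R,4aR,8aR)-5,5,8a-trimethyl-2-methylidenedecahydronaphthalen-1-yl]pent-2-en-1-yl]oxy}-3-oxopropanoic acid
Conditions: 24 (1.2 equiv), toluene, 100 °C
Reagents that add atoms: 2,2-dimethyl-1,3-dioxane-4,6-dione (24), CC1(C)OC(=O)CC(=O)O1
Why: Thermal acylation of an alcohol by Meldrum's acid (ring opening with loss of acetone) gives the malonic half ester directly, so no carboxyl protecting group is needed.

**Compound list**

1 | methyl (2E)-3,7-dimethylocta-2,6-dienoate (methyl geranate) | COC(=O)/C=C(\C)CCC=C(C)C | starting material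
2 | methyl (2E)-7-chloro-3,7-dimethyloct-2-enoate | COC(=O)/C=C(\C)CCCC(C)(C)Cl | intermediate
3 | allyltrimethylsilane | C=CC[Si](C)(C)C | starting material
4 | methyl (2E)-3,7,7-trimethyldeca-2,9-dienoate | COC(=O)/C=C(\C)CCCC(C)(C)CC=C | intermediate
5 | (2E)-3,7,7-trimethyldeca-2,9-dienoic acid | OC(=O)/C=C(\C)CCCC(C)(C)CC=C | intermediate
6 | 1,3-oxazolidin-2-one | O=C1NCCO1 | starting material
7 | 2,2-dimethylpropanoic (2E)-3,7,7-trimethyldeca-2,9-dienoic anhydride (mixed pivalic anhydride) | CC(C)(C)C(=O)OC(=O)/C=C(\C)CCCC(C)(C)CC=C | intermediate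
8 | 3-[(2E)-3,7,7-trimethyldeca-2,9-dienoyl]-1,3-oxazolidin-2-one | O=C(/C=C(\C)CCCC(C)(C)CC=C)N1CCOC1=O | intermediate
9 | (E)-but-2-enal (crotonaldehyde) | C/C=C/C=O | starting material
10 | 3-[(2E,9E)-3,7,7-trimethyl-11-oxoundeca-2,9-dienoyl]-1,3-oxazolidin-2-one | O=C(/C=C(\C)CCCC(C)(C)C/C=C/C=O)N1CCOC1=O | intermediate
11 | 3-[(2E,8E,10E)-11-{[tert-butyl(dimethyl)silyl]oxy}-3,7,7-trimethylundeca-2,8,10-trienoyl]-1,3-oxazolidin-2-one | O=C(/C=C(\C)CCCC(C)(C)/C=C/C=C/O[Si](C)(C)C(C)(C)C)N1CCOC1=O | intermediate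
12 | 3-{[(1S,2R,4aR,8aR)-2-{[tert-butyl(dimethyl)silyl]oxy}-5,5,8a-trimethyl-1,2,4a,5,6,7,8,8a-octahydronaphthalen-1-yl]carbonyl}-1,3-oxazolidin-2-one | O=C([C@@H]1[C@H](O[Si](C)(C)C(C)(C)C)C=C[C@@H]2C(C)(C)CCC[C@@]12C)N1CCOC1=O | intermediate
13 | [(1R,2R,4aR,8aR)-2-{[tert-butyl(dimethyl)silyl]oxy}-5,5,8a-trimethyl-1,2,4a,5,6,7,8,8a-octahydronaphthalen-1-yl]methanol | OC[C@@H]1[C@H](O[Si](C)(C)C(C)(C)C)C=C[C@@H]2C(C)(C)CCC[C@@]12C | intermediate
14 | (1S,2R,4aR,8aR)-2-{[tert-butyl(dimethyl)silyl]oxy}-5,5,8a-trimethyl-1,2,4a,5,6,7,8,8a-octahydronaphthalene-1-carbaldehyde | O=C[C@@H]1[C@H](O[Si](C)(C)C(C)(C)C)C=C[C@@H]2C(C)(C)CCC[C@@]12C | intermediate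
15 | 1-(triphenyl-λ5-phosphanylidene)propan-2-one | CC(=O)C=P(c1ccccc1)(c1ccccc1)c1ccccc1 | starting material
16 | (3E)-4-[(1S,2R,4aR,8aR)-2-{[tert-butyl(dimethyl)silyl]oxy}-5,5,8a-trimethyl-1,2,4a,5,6,7,8,8a-octahydronaphthalen-1-yl]but-3-en-2-one | CC(=O)/C=C/[C@@H]1[C@H](O[Si](C)(C)C(C)(C)C)C=C[C@@H]2C(C)(C)CCC[C@@]12C | intermediate
17 | 4-[(1S,2R,4aR,8aR)-2-{[tert-butyl(dimethyl)silyl]oxy}-5,5,8a-trimethyldecahydronaphthalen-1-yl]butan-2-one | CC(=O)CC[C@@H]1[C@H](O[Si](C)(C)C(C)(C)C)CC[C@@H]2C(C)(C)CCC[C@@]12C | intermediate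
18 | triethyl phosphonoacetate | CCOC(=O)CP(=O)(OCC)OCC | starting material
19 | ethyl (2E)-5-[(1S,2R,4aR,8aR)-2-{[tert-butyl(dimethyl)silyl]oxy}-5,5,8a-trimethyldecahydronaphthalen-1-yl]-3-methylpent-2-enoate | CCOC(=O)/C=C(\C)CC[C@@H]1[C@H](O[Si](C)(C)C(C)(C)C)CC[C@@H]2C(C)(C)CCC[C@@]12C | intermediate
20 | ethyl (2E)-5-[(1S,2R,4aR,8aR)-2-hydroxy-5,5,8a-trimethyldecahydronaphthalen-1-yl]-3-methylpent-2-enoate | CCOC(=O)/C=C(\C)CC[C@@H]1[C@H](O)CC[C@@H]2C(C)(C)CCC[C@@]12C | intermediate
21 | ethyl (2E)-3-methyl-5-[(1S,4aR,8aR)-5,5,8a-trimethyl-2-oxodecahydronaphthalen-1-yl]pent-2-enoate | CCOC(=O)/C=C(\C)CC[C@@H]1C(=O)CC[C@@H]2C(C)(C)CCC[C@@]12C | intermediate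
22 | ethyl (2E)-3-methyl-5-[(1R,4aR,8aR)-5,5,8a-trimethyl-2-methylidenedecahydronaphthalen-1-yl]pent-2-enoate | CCOC(=O)/C=C(\C)CC[C@@H]1C(=C)CC[C@@H]2C(C)(C)CCC[C@@]12C | intermediate
23 | (2E)-3-methyl-5-[(1R,4aR,8aR)-5,5,8a-trimethyl-2-methylidenedecahydronaphthalen-1-yl]pent-2-en-1-ol | OC/C=C(\C)CC[C@@H]1C(=C)CC[C@@H]2C(C)(C)CCC[C@@]12C | intermediate
24 | 2,2-dimethyl-1,3-dioxane-4,6-dione (Meldrum's acid) | CC1(C)OC(=O)CC(=O)O1 | starting material
25 | 3-{[(2E)-3-methyl-5-[(1R,4aR,8aR)-5,5,8a-trimethyl-2-methylidenedecahydronaphthalen-1-yl]pent-2-en-1-yl]oxy}-3-oxopropanoic acid | C=C1CC[C@@H]2C(C)(C)CCC[C@@]2(C)[C@@H]1CC/C(C)=C/COC(=O)CC(=O)O | target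

**Step count**

Total steps: 17. Longest linear sequence: 17 steps (from methyl geranate 1).

**Steps most likely to fail**

Step 7. The β,β-disubstituted dienophile may add too slowly, so that loss of the silyl group from the dienol ether wins, or the chelate may give insufficient endo or facial selectivity. The fallback hands control to a covalently bound auxiliary and a stoichiometric aluminium Lewis acid. It sets out from acid 5: the mixed anhydride 7 is formed as in step 4 and treated with (4R)-4-benzyl-1,3-oxazolidin-2-one and LiCl to give (4R)-4-benzyl-3-[(2E)-3,7,7-trimethyldeca-2,9-dienoyl]-1,3-oxazolidin-2-one F1. Cross-metathesis with crotonaldehyde 9 gives the 11-oxo enal imide F2, and TBSOTf/Et3N gives the 11-silyloxy triene imide F3. Me2AlCl (1.4 equiv, CH2Cl2, −30 °C) should then close both rings through the chelated s-cis imide, the benzyl group covering the Si face of C9, to give the auxiliary-bearing cycloadduct F4. LiBH4 removes the auxiliary and the route is rejoined at alcohol 13.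

Step 2. After ionisation the tertiary cation may lose a proton, or the released HCl may protodesilylate the allylsilane, instead of forming the C–C bond. The fallback builds the quaternary carbon by conjugate addition before the enoate exists. It sets out from allyltrimethylsilane 3: Hosomi–Sakurai conjugate allylation of diethyl isopropylidenemalonate (TiCl4, CH2Cl2, −78 °C) gives diethyl 2-(2-methylpent-4-en-2-yl)propanedioate F5. Krapcho dealkoxycarbonylation (LiCl, wet DMSO, 160 °C) gives ethyl 3,3-dimethylhex-5-enoate F6, LiAlH4 gives 3,3-dimethylhex-5-en-1-ol F7, and I2/PPh3/imidazole gives 6-iodo-4,4-dimethylhex-1-ene F8. Alkylation of the dianion of methyl acetoacetate (NaH, then nBuLi) gives methyl 7,7-dimethyl-3-oxodec-9-enoate F9. Its enol phosphate, methyl (2Z)-3-[(diethoxyphosphoryl)oxy]-7,7-dimethyldeca-2,9-dienoate F10 (NaH, ClP(O)(OEt)2), is methylated with Me2CuLi with retention of geometry, which returns the route to ester 4.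

Step 8. Hydride may attack the ring carbonyl of the oxazolidinone instead of the hindered acyl carbonyl and open the heterocycle. The fallback replaces hydride by a small, soft thiolate and then reduces partially. It sets out from imide 12: LiSEt (EtSH, nBuLi, THF, 0 °C) gives S-ethyl (1S,2R,4aR,8aR)-2-{[tert-butyl(dimethyl)silyl]oxy}-5,5,8a-trimethyl-1,2,4a,5,6,7,8,8a-octahydronaphthalene-1-carbothioate F11. Fukuyama reduction (Et3SiH, Pd/C, acetone, rt) gives the aldehyde directly, so the route is rejoined at 14 without passing through 13.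

Further compounds
F1 | step 7 | (4R)-4-benzyl-3-[(2E)-3,7,7-trimethyldeca-2,9-dienoyl]-1,3-oxazolidin-2-one | O=C(/C=C(\C)CCCC(C)(C)CC=C)N1[C@H](Cc2ccccc2)COC1=O
F2 | step 7 | (4R)-4-benzyl-3-[(2E,9E)-3,7,7-trimethyl-11-oxoundeca-2,9-dienoyl]-1,3-oxazolidin-2-one | O=C(/C=C(\C)CCCC(C)(C)C/C=C/C=O)N1[C@H](Cc2ccccc2)COC1=O
F3 | step 7 | (4R)-4-benzyl-3-[(2E,8E,10E)-11-{[tert-butyl(dimethyl)silyl]oxy}-3,7,7-trimethylundeca-2,8,10-trienoyl]-1,3-oxazolidin-2-one | O=C(/C=C(\C)CCCC(C)(C)/C=C/C=C/O[Si](C)(C)C(C)(C)C)N1[C@H](Cc2ccccc2)COC1=O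
F4 | step 7 | (4R)-4-benzyl-3-{[(1S,2R,4aR,8aR)-2-{[tert-butyl(dimethyl)silyl]oxy}-5,5,8a-trimethyl-1,2,4a,5,6,7,8,8a-octahydronaphthalen-1-yl]carbonyl}-1,3-oxazolidin-2-one | O=C([C@@H]1[C@H](O[Si](C)(C)C(C)(C)C)C=C[C@@H]2C(C)(C)CCC[C@@]12C)N1[C@H](Cc2ccccc2)COC1=O
F5 | step 2 | diethyl 2-(2-methylpent-4-en-2-yl)propanedioate | CCOC(=O)C(C(=O)OCC)C(C)(C)CC=C
F6 | step 2 | ethyl 3,3-dimethylhex-5-enoate | CCOC(=O)CC(C)(C)CC=C
F7 | step 2 | 3,3-dimethylhex-5-en-1-ol | OCCC(C)(C)CC=C
F8 | step 2 | 6-iodo-4,4-dimethylhex-1-ene | ICCC(C)(C)CC=C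
F9 | step 2 | methyl 7,7-dimethyl-3-oxodec-9-enoate | COC(=O)CC(=O)CCCC(C)(C)CC=C
F10 | step 2 | methyl (2Z)-3-[(diethoxyphosphoryl)oxy]-7,7-dimethyldeca-2,9-dienoate | COC(=O)/C=C(\OP(=O)(OCC)OCC)CCCC(C)(C)CC=C
F11 | step 8 | S-ethyl (1S,2R,4aR,8aR)-2-{[tert-butyl(dimethyl)silyl]oxy}-5,5,8a-trimethyl-1,2,4a,5,6,7,8,8a-octahydronaphthalene-1-carbothioate | CCSC(=O)[C@@H]1[C@H](O[Si](C)(C)C(C)(C)C)C=C[C@@H]2C(C)(C)CCC[C@@]12C
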